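## Retrosynthetic overview

1. Target ⇒ macrocyclic 3Z,7E-diene acetate: both oxiranes are added last by catalyst-controlled (Shi) epoxidation; the acetate comes from the C10 carbinol.
2. Key disconnection C10–C11: the 12-membered ring is closed by an intramolecular Nozaki–Hiyama (Barbier-type) allylation. A 2-(chloromethyl)cyclohexenone becomes an allylchromium that attacks a tethered aldehyde through C11, so ring closure, C10, C11 and the exo-methylene ketone arise in one step (no RCM or olefination ring closure).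
3. Open-chain precursor ⇒ (Z)-vinyl iodide on ring A (Zhao olefination, sets 3Z) + C5–C10 alkylzinc (Negishi carboalumination sets 7E), joined by Negishi coupling; C18 is added afterwards by α-iodination and Stille hydroxymethylation.
4. Ring A with C1 ⇒ rhodium-catalysed enantioselective vinyl addition that desymmetrises 4,4-dimethylcyclohexa-2,5-dienone.
5. Ring order: ring A is present from step 1; 12-membered ring in step 13; the two oxiranes in step 15.

Assumption: the SMILES is taken literally as (1R,3R,4S,7R,8R,10R,11S) in bicyclo[9.3.1]pentadecane (verticillane) numbering (C1, C11 bridgeheads; C15 = CMe2; C18 = exocyclic CH2), i.e. C2 and C10 on opposite faces of ring A, a 3,4-oxirane derived from a 3Z alkene and a 7,8-oxirane from a 7E alkene; these atom labels are used throughout.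

## Route

Step 1
Reactants: 1 4,4-dimethylcyclohex-2-en-1-one
Product: 2 4,4-dimethylcyclohexa-2,5-dien-1-one
Conditions: DDQ (1.3 equiv), TsOH·H2O (cat.), 1,4-dioxane, reflux
Reagents that add atoms: none
Why: DDQ dehydrogenation of the enone gives the cross-conjugated dienone, which cannot tautomerise to a phenol because C4 is quaternary; no stereocentre is made.

Step 2
Reactants: 2 4,4-dimethylcyclohexa-2,5-dien-1-one
Product: 3 (5S)-5-ethenyl-4,4-dimethylcyclohex-2-en-1-one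
Conditions: K[CH2=CHBF3] (1.3 equiv), [Rh(cod)2]PF6 (3 mol%), (S)-BINAP (3.3 mol%), toluene/H2O 10:1, 100 °C
Reagents that add atoms: potassium vinyltrifluoroborate, [K+].C=C[B-](F)(F)F
Why: Hayashi–Miyaura rhodium-catalysed asymmetric 1,4-addition, in which the two enone units are homotopic so that enantioface choice alone decides the outcome, and (S)-BINAP (the ligand enantiomer that gives (S)-3-substituted cyclohexanones from cyclohex-2-enone) sets C1 (5S in 3, the arrangement that is 1R in the target), quinone monoketals showing that a quaternary neighbour is tolerated.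

Step 3
Reactants: 3 (5S)-5-ethenyl-4,4-dimethylcyclohex-2-en-1-one
Product: 4 2-[(1R)-2,2-dimethyl-5-oxocyclohex-3-en-1-yl]acetaldehyde
Conditions: PdCl2(PhCN)2 (10 mol%), CuCl2·2H2O (10 mol%), AgNO2 (5 mol%), O2 (1 atm), tBuOH/MeNO2 15:1, 25 °C
Reagents that add atoms: dioxygen, O=O
Why: Aldehyde-selective (anti-Markovnikov) Wacker oxidation with nitrite co-catalysis puts oxygen on the terminal carbon of the hindered vinyl group, while the electron-poor enone alkene is not oxidised and the non-enolisable C1 stereocentre is untouched.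

Step 4
Reactants: 4 2-[(1R)-2,2-dimethyl-5-oxocyclohex-3-en-1-yl]acetaldehyde
Product: 5 (5R)-5-[(2Z)-3-iodobut-2-en-1-yl]-4,4-dimethylcyclohex-2-en-1-one
Conditions: EtPPh3I, nBuLi, THF, 0 °C; I2, −78 °C; NaN(SiMe3)2, −20 °C; then 4, −78 → −20 °C
Reagents that add atoms: ethyltriphenylphosphonium iodide, CC[P+](c1ccccc1)(c1ccccc1)c1ccccc1.[I-]; iodine, II
Why: Stork–Zhao (α-iodo ylide) Wittig olefination reacts only with the aldehyde at −78 °C and gives the (Z)-2-iodoalkene (iodine cis to C2), which fixes the later 3Z geometry.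

Step 5
Reactants: 6 tert-butyl(but-3-yn-1-yloxy)dimethylsilane
Product: 9 (3E)-6-[(tert-butyldimethylsilyl)oxy]-4-methylhex-3-en-1-ol, via alkenyldimethylalane 7 (not isolated), via lithium alkenylalanate 8 (not isolated)
Conditions: Me3Al (2 equiv), Cp2ZrCl2 (0.2 equiv), CH2Cl2, 0 → 25 °C; volatiles removed; nBuLi, THF/hexane, −30 °C; ethylene oxide, −30 → 0 °C; aq. KNaC4H4O6 work-up
Reagents that add atoms: trimethylaluminium, C[Al](C)C; ethylene oxide, C1CO1
Why: Negishi zirconium-catalysed carboalumination adds methyl and aluminium syn across the alkyne (methyl on the internal carbon), which sets the 7E trisubstituted alkene, and the more nucleophilic alanate opens ethylene oxide with retention at the alkenyl carbon.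

Step 6
Reactants: 9 (3E)-6-[(tert-butyldimethylsilyl)oxy]-4-methylhex-3-en-1-ol
Product: 10 tert-butyl{[(3E)-6-iodo-3-methylhex-3-en-1-yl]oxy}dimethylsilane
Conditions: I2, PPh3, imidazole, CH2Cl2, 0 °C
Reagents that add atoms: iodine, II
Why: Appel-type iodination turns the primary alcohol into the iodide by SN2 displacement of the alkoxyphosphonium, leaving silyl ether and alkene untouched.

Step 7
Reactants: 10 tert-butyl{[(3E)-6-iodo-3-methylhex-3-en-1-yl]oxy}dimethylsilane; 5 (5R)-5-[(2Z)-3-iodobut-2-en-1-yl]-4,4-dimethylcyclohex-2-en-1-one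
Product: 12 (5R)-5-{(2Z,6E)-9-[(tert-butyldimethylsilyl)oxy]-3,7-dimethylnona-2,6-dien-1-yl}-4,4-dimethylcyclohex-2-en-1-one, via alkylzinc iodide 11 (not isolated)
Conditions: 10, Zn dust (activated with BrCH2CH2Br, Me3SiCl), LiCl, THF, 40 °C; then 5, Pd(PPh3)4 (5 mol%), THF, 50 °C
Reagents that add atoms: none
Why: Negishi sp3–sp2 cross-coupling, in which alkylzinc iodide 11 does not add to the enone and palladium-catalysed coupling with the vinyl iodide proceeds with retention, so C5 takes the place of iodine cis to C2 (3Z).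

Step 8
Reactants: 12 (5R)-5-{(2Z,6E)-9-[(tert-butyldimethylsilyl)oxy]-3,7-dimethylnona-2,6-dien-1-yl}-4,4-dimethylcyclohex-2-en-1-one
Product: 13 (5R)-5-{(2Z,6E)-9-[(tert-butyldimethylsilyl)oxy]-3,7-dimethylnona-2,6-dien-1-yl}-2-iodo-4,4-dimethylcyclohex-2-en-1-one
Conditions: I2 (1.5 equiv), pyridine, CH2Cl2, 0 → 25 °C
Reagents that add atoms: iodine, II
Why: Johnson α-iodination of an enone (pyridine conjugate addition, iodination of the enolate, E1cB loss of pyridine), known for 4,4-dimethylcyclohexenone, puts iodine on C12 only, the isolated alkenes surviving because their iodine adducts revert.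

Step 9
Reactants: 13 (5R)-5-{(2Z,6E)-9-[(tert-butyldimethylsilyl)oxy]-3,7-dimethylnona-2,6-dien-1-yl}-2-iodo-4,4-dimethylcyclohex-2-en-1-one
Product: 14 (5R)-5-{(2Z,6E)-9-[(tert-butyldimethylsilyl)oxy]-3,7-dimethylnona-2,6-dien-1-yl}-2-(hydroxymethyl)-4,4-dimethylcyclohex-2-en-1-one
Conditions: Bu3SnCH2OH (1.5 equiv), Pd(PPh3)4 (5 mol%), 1,4-dioxane, 90 °C
Reagents that add atoms: (tributylstannyl)methanol, CCCC[Sn](CO)(CCCC)CCCC
Why: Stille coupling of the α-iodoenone transfers the hydroxymethyl group (C18) to C12 in preference to butyl.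

Step 10
Reactants: 14 (5R)-5-{(2Z,6E)-9-[(tert-butyldimethylsilyl)oxy]-3,7-dimethylnona-2,6-dien-1-yl}-2-(hydroxymethyl)-4,4-dimethylcyclohex-2-en-1-one
Product: 16 (5R)-5-{(2Z,6E)-9-[(tert-butyldimethylsilyl)oxy]-3,7-dimethylnona-2,6-dien-1-yl}-2-(chloromethyl)-4,4-dimethylcyclohex-2-en-1-one, via allylic mesylate 15 (not isolated)
Conditions: MsCl, LiCl, 2,4,6-collidine, DMF, 0 °C
Reagents that add atoms: lithium chloride, [Li+].[Cl-]
Why: Collington–Meyers chlorination (mesylate 15 displaced by chloride) gives the allylic chloride under a non-nucleophilic base, and SN2 versus SN2' attack is immaterial because both allylic isomers lead to the same allylmetal.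

Step 11
Reactants: 16 (5R)-5-{(2Z,6E)-9-[(tert-butyldimethylsilyl)oxy]-3,7-dimethylnona-2,6-dien-1-yl}-2-(chloromethyl)-4,4-dimethylcyclohex-2-en-1-one
Product: 17 (5R)-2-(chloromethyl)-5-[(2Z,6E)-9-hydroxy-3,7-dimethylnona-2,6-dien-1-yl]-4,4-dimethylcyclohex-2-en-1-one
Conditions: HF (48% aq.), MeCN, 0 °C
Reagents that add atoms: none
Why: HF cleaves the primary silyl ether by Si–F bond formation under acidic conditions that the base-sensitive 2-(chloromethyl)enone tolerates.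

Step 12
Reactants: 17 (5R)-2-(chloromethyl)-5-[(2Z,6E)-9-hydroxy-3,7-dimethylnona-2,6-dien-1-yl]-4,4-dimethylcyclohex-2-en-1-one
Product: 18 (5R)-2-(chloromethyl)-5-[(2Z,6E)-3,7-dimethyl-9-oxonona-2,6-dien-1-yl]-4,4-dimethylcyclohex-2-en-1-one
Conditions: Dess–Martin periodinane, NaHCO3, CH2Cl2, 0 → 25 °C; used at once
Reagents that add atoms: none
Why: Dess–Martin oxidation under buffered, base-free conditions gives the β,γ-unsaturated aldehyde without moving the 7E alkene into conjugation.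

Step 13
Reactants: 18 (5R)-2-(chloromethyl)-5-[(2Z,6E)-3,7-dimethyl-9-oxonona-2,6-dien-1-yl]-4,4-dimethylcyclohex-2-en-1-one
Product: 20 (1R,3Z,7E,10R,11S)-10-hydroxy-4,8,15,15-tetramethyl-12-methylidenebicyclo[9.3.1]pentadeca-3,7-dien-13-one, via allylchromium dichloride 19 (not isolated)
Conditions: CrCl2 (8 equiv), NaI (cat.), THF/DMF 3:1, 25 °C, syringe-pump addition of 18 over 12 h (final 2 mM); aq. work-up
Reagents that add atoms: none
Why: Intramolecular Nozaki–Hiyama allylation (Barbier-type macrocyclisation, the reaction type used to close cembranoid rings), in which allylchromium 19 adds to the aldehyde through its γ-carbon C11 in a six-membered Zimmerman–Traxler chair, C11 being attacked axially on the face opposite the pseudoaxial C15 methyl and opposite the equatorial C1 side chain (trans C1/C11 bonds, 11S), the ring-fixed E-type allyl unit with an equatorial aldehyde residue giving the anti C10–OH/C11–C15 relationship (10R), and the allylic shift unveiling the C12=C18 exo-methylene ketone.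

Step 14
Reactants: 20 (1R,3Z,7E,10R,11S)-10-hydroxy-4,8,15,15-tetramethyl-12-methylidenebicyclo[9.3.1]pentadeca-3,7-dien-13-one
Product: 21 (1R,3Z,7E,10R,11S)-4,8,15,15-tetramethyl-12-methylidene-13-oxobicyclo[9.3.1]pentadeca-3,7-dien-10-yl acetate
Conditions: Ac2O, pyridine, DMAP (cat.), CH2Cl2, 0 → 25 °C
Reagents that add atoms: acetic anhydride, CC(=O)OC(C)=O
Why: DMAP-catalysed acylation of the C10 alcohol with acetic anhydride; no stereocentre is affected.

Step 15
Reactants: 21 (1R,3Z,7E,10R,11S)-4,8,15,15-tetramethyl-12-methylidene-13-oxobicyclo[9.3.1]pentadeca-3,7-dien-10-yl acetate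
Product: 24 (1R,3R,4S,7R,8R,10R,11S)-3,4:7,8-diepoxy-4,8,15,15-tetramethyl-12-methylidene-13-oxobicyclo[9.3.1]pentadecan-10-yl acetate, via 7,8-monoepoxide 22 (not isolated), via 3,4-monoepoxide 23 (not isolated)
Conditions: D-fructose-derived Shi ketone (0.6 equiv), Oxone (KHSO5), K2CO3, Bu4NHSO4, MeCN/(MeO)2CH2/aq. Na2B4O7 buffer (pH 10.5), 0 °C
Reagents that add atoms: potassium peroxymonosulfate (Oxone), [K+].[O-]S(=O)(=O)OO
Why: Shi asymmetric epoxidation, in which the chiral dioxirane reacts through a spiro transition state with the single vinylic hydrogen of each trisubstituted alkene in the hindered quadrant, which for both the 3Z and the 7E alkene is the face giving R at the CH carbon (3R,4S and 7R,8R), these being taken to be the outer faces open to peripheral attack on the 12-membered ring, while the electron-poor exo-methylene enone and the acetate do not react at 0 °C.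

## Compound list

1 | 4,4-dimethylcyclohex-2-en-1-one | CC1(C)CCC(=O)C=C1 | starting material
2 | 4,4-dimethylcyclohexa-2,5-dien-1-one | CC1(C)C=CC(=O)C=C1 | intermediate
3 | (5S)-5-ethenyl-4,4-dimethylcyclohex-2-en-1-one | O=C1C=CC(C)(C)[C@H](C=C)C1 | intermediate
4 | 2-[(1R)-2,2-dimethyl-5-oxocyclohex-3-en-1-yl]acetaldehyde | O=C1C=CC(C)(C)[C@H](CC=O)C1 | intermediate
5 | (5R)-5-[(2Z)-3-iodobut-2-en-1-yl]-4,4-dimethylcyclohex-2-en-1-one | O=C1C=CC(C)(C)[C@H](C/C=C(/C)I)C1 | intermediate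
6 | tert-butyl(but-3-yn-1-yloxy)dimethylsilane | C#CCCO[Si](C)(C)C(C)(C)C | starting material
7 | {(1E)-4-[(tert-butyldimethylsilyl)oxy]-2-methylbut-1-en-1-yl}dimethylalumane | C[Al](C)/C=C(\C)CCO[Si](C)(C)C(C)(C)C | intermediate
8 | lithium butyl{(1E)-4-[(tert-butyldimethylsilyl)oxy]-2-methylbut-1-en-1-yl}dimethylaluminate | [Li+].CCCC[Al-](C)(C)/C=C(\C)CCO[Si](C)(C)C(C)(C)C | intermediate
9 | (3E)-6-[(tert-butyldimethylsilyl)oxy]-4-methylhex-3-en-1-ol | OCC/C=C(\C)CCO[Si](C)(C)C(C)(C)C | intermediate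
10 | tert-butyl{[(3E)-6-iodo-3-methylhex-3-en-1-yl]oxy}dimethylsilane | ICC/C=C(\C)CCO[Si](C)(C)C(C)(C)C | intermediate
11 | {(3E)-6-[(tert-butyldimethylsilyl)oxy]-4-methylhex-3-en-1-yl}zinc iodide | I[Zn]CC/C=C(\C)CCO[Si](C)(C)C(C)(C)C | intermediate
12 | (5R)-5-{(2Z,6E)-9-[(tert-butyldimethylsilyl)oxy]-3,7-dimethylnona-2,6-dien-1-yl}-4,4-dimethylcyclohex-2-en-1-one | O=C1C=CC(C)(C)[C@H](C/C=C(/C)CC/C=C(\C)CCO[Si](C)(C)C(C)(C)C)C1 | intermediate
13 | (5R)-5-{(2Z,6E)-9-[(tert-butyldimethylsilyl)oxy]-3,7-dimethylnona-2,6-dien-1-yl}-2-iodo-4,4-dimethylcyclohex-2-en-1-one | O=C1C(I)=CC(C)(C)[C@H](C/C=C(/C)CC/C=C(\C)CCO[Si](C)(C)C(C)(C)C)C1 | intermediate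
14 | (5R)-5-{(2Z,6E)-9-[(tert-butyldimethylsilyl)oxy]-3,7-dimethylnona-2,6-dien-1-yl}-2-(hydroxymethyl)-4,4-dimethylcyclohex-2-en-1-one | O=C1C(CO)=CC(C)(C)[C@H](C/C=C(/C)CC/C=C(\C)CCO[Si](C)(C)C(C)(C)C)C1 | intermediate
15 | [(4R)-4-{(2Z,6E)-9-[(tert-butyldimethylsilyl)oxy]-3,7-dimethylnona-2,6-dien-1-yl}-3,3-dimethyl-6-oxocyclohex-1-en-1-yl]methyl methanesulfonate | O=C1C(COS(C)(=O)=O)=CC(C)(C)[C@H](C/C=C(/C)CC/C=C(\C)CCO[Si](C)(C)C(C)(C)C)C1 | intermediate
16 | (5R)-5-{(2Z,6E)-9-[(tert-butyldimethylsilyl)oxy]-3,7-dimethylnona-2,6-dien-1-yl}-2-(chloromethyl)-4,4-dimethylcyclohex-2-en-1-one | O=C1C(CCl)=CC(C)(C)[C@H](C/C=C(/C)CC/C=C(\C)CCO[Si](C)(C)C(C)(C)C)C1 | intermediate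
17 | (5R)-2-(chloromethyl)-5-[(2Z,6E)-9-hydroxy-3,7-dimethylnona-2,6-dien-1-yl]-4,4-dimethylcyclohex-2-en-1-one | O=C1C(CCl)=CC(C)(C)[C@H](C/C=C(/C)CC/C=C(\C)CCO)C1 | intermediate
18 | (5R)-2-(chloromethyl)-5-[(2Z,6E)-3,7-dimethyl-9-oxonona-2,6-dien-1-yl]-4,4-dimethylcyclohex-2-en-1-one | O=C1C(CCl)=CC(C)(C)[C@H](C/C=C(/C)CC/C=C(\C)CC=O)C1 | intermediate
19 | dichloro{[(4R)-4-[(2Z,6E)-3,7-dimethyl-9-oxonona-2,6-dien-1-yl]-3,3-dimethyl-6-oxocyclohex-1-en-1-yl]methyl}chromium | O=C1C(C[Cr](Cl)Cl)=CC(C)(C)[C@H](C/C=C(/C)CC/C=C(\C)CC=O)C1 | intermediate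
20 | (1R,3Z,7E,10R,11S)-10-hydroxy-4,8,15,15-tetramethyl-12-methylidenebicyclo[9.3.1]pentadeca-3,7-dien-13-one | C=C1C(=O)C[C@H]2C/C=C(/C)CC/C=C(\C)C[C@@H](O)[C@H]1C2(C)C | intermediate
21 | (1R,3Z,7E,10R,11S)-4,8,15,15-tetramethyl-12-methylidene-13-oxobicyclo[9.3.1]pentadeca-3,7-dien-10-yl acetate | C=C1C(=O)C[C@H]2C/C=C(/C)CC/C=C(\C)C[C@@H](OC(C)=O)[C@H]1C2(C)C | intermediate
22 | (1R,3Z,7R,8R,10R,11S)-7,8-epoxy-4,8,15,15-tetramethyl-12-methylidene-13-oxobicyclo[9.3.1]pentadec-3-en-10-yl acetate | C=C1C(=O)C[C@H]2C/C=C(/C)CC[C@H]3O[C@]3(C)C[C@@H](OC(C)=O)[C@H]1C2(C)C | intermediate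
23 | (1R,3R,4S,7E,10R,11S)-3,4-epoxy-4,8,15,15-tetramethyl-12-methylidene-13-oxobicyclo[9.3.1]pentadec-7-en-10-yl acetate | C=C1C(=O)C[C@H]2C[C@H]3O[C@@]3(C)CC/C=C(\C)C[C@@H](OC(C)=O)[C@H]1C2(C)C | intermediate
24 | (1R,3R,4S,7R,8R,10R,11S)-3,4:7,8-diepoxy-4,8,15,15-tetramethyl-12-methylidene-13-oxobicyclo[9.3.1]pentadecan-10-yl acetate (CNP0339728.7) | C=C1C(=O)C[C@H]2C[C@H]3O[C@@]3(C)CC[C@H]3O[C@]3(C)C[C@@H](OC(C)=O)[C@H]1C2(C)C | target

## Step count

Total: 15 steps. Longest linear sequence: 13 steps (steps 1–4 and 7–15, 1 → 24); the side branch is steps 5–6.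

## Three steps most likely to fail

**Step 13 (ring closure).** Risks are oligomerisation, attack through C18 (14-membered ring), or the wrong face at C11 or C10. The fallback below secures attack through C11 and a closed transition state for C10; it does not by itself correct a wrong face at C11. It sets out from chloro alcohol 17. Palladium-catalysed borylation (Pd2(dba)3, bis(pinacolato)diboron, toluene, 50 °C) replaces chloride by boron and gives the allylboronate alcohol F1. Dess–Martin oxidation gives the boronate aldehyde F2. Heated at 2 mM in toluene (80 °C), F2 closes the ring by a metal-free, Lewis-acid-free intramolecular allylboration that can only go through C11 and a closed chair, giving the pinacol borate ester F3. Hydrolytic work-up then returns to the route at 20.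

**Step 2 (vinyl addition next to the quaternary carbon).** Risks are low rate, low ee, or double addition. The fallback sets out from dienone 2. Copper-catalysed addition of bis(but-3-enyl)zinc (Cu(OTf)2, Feringa's binaphthol bis(1-phenylethyl)amine phosphoramidite, the enantiomer that gives (S)-3-alkylcyclohexanones, toluene, −30 °C), a reaction class established for 4,4-disubstituted dienones, gives the butenyl ketone F4. One-position alkene isomerisation with the Grotjahn catalyst [Cp*Ru(NCMe)(iPr2P–Im)]PF6 (Im = 4-tert-butyl-1-methylimidazol-2-yl) gives the (E)-but-2-enyl ketone F5. Cleavage of the electron-rich alkene (OsO4 cat., NaIO4, 2,6-lutidine, dioxane/H2O) returns to the route at aldehyde 4.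

**Step 15 (double epoxidation on the macrocycle).** The risk is that the ring conformation exposes the wrong face of one alkene, most likely the 3Z one, and overrides the catalyst. The fallback sets out from 14 and moves the epoxidation to the open-chain stage, where only the catalyst decides. The same Shi conditions give, through the 7,8-monoepoxide F6 and the 3,4-monoepoxide F7, the diepoxide F8. Bu4NF removes the silyl group to give the diol F9. Corey–Kim chlorination (N-chlorosuccinimide, Me2S, CH2Cl2, −20 °C), which converts only the allylic alcohol, gives the chloro alcohol F10. Dess–Martin oxidation gives the chloro aldehyde F11. CrCl2 ring closure as in step 13, through the allylchromium F12, gives the diepoxy macrocyclic alcohol F13. Acetylation as in step 14 returns to the route at 24.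

## Further compounds

F1 | step 13 | (5R)-5-[(2Z,6E)-9-hydroxy-3,7-dimethylnona-2,6-dien-1-yl]-4,4-dimethyl-2-[(4,4,5,5-tetramethyl-1,3,2-dioxaborolan-2-yl)methyl]cyclohex-2-en-1-one | O=C1C(CB2OC(C)(C)C(C)(C)O2)=CC(C)(C)[C@H](C/C=C(/C)CC/C=C(\C)CCO)C1
F2 | step 13 | (5R)-5-[(2Z,6E)-3,7-dimethyl-9-oxonona-2,6-dien-1-yl]-4,4-dimethyl-2-[(4,4,5,5-tetramethyl-1,3,2-dioxaborolan-2-yl)methyl]cyclohex-2-en-1-one | O=C1C(CB2OC(C)(C)C(C)(C)O2)=CC(C)(C)[C@H](C/C=C(/C)CC/C=C(\C)CC=O)C1
F3 | step 13 | 2-{[(1R,3Z,7E,10R,11S)-4,8,15,15-tetramethyl-12-methylidene-13-oxobicyclo[9.3.1]pentadeca-3,7-dien-10-yl]oxy}-4,4,5,5-tetramethyl-1,3,2-dioxaborolane | C=C1C(=O)C[C@H]2C/C=C(/C)CC/C=C(\C)C[C@@H](OB3OC(C)(C)C(C)(C)O3)[C@H]1C2(C)C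
F4 | step 2 | (5R)-5-(but-3-en-1-yl)-4,4-dimethylcyclohex-2-en-1-one | O=C1C=CC(C)(C)[C@H](CCC=C)C1
F5 | step 2 | (5R)-5-[(2E)-but-2-en-1-yl]-4,4-dimethylcyclohex-2-en-1-one | O=C1C=CC(C)(C)[C@H](C/C=C/C)C1
F6 | step 15 | (5R)-5-[(2Z)-5-{(2R,3R)-3-[2-((tert-butyldimethylsilyl)oxy)ethyl]-3-methyloxiran-2-yl}-3-methylpent-2-en-1-yl]-2-(hydroxymethyl)-4,4-dimethylcyclohex-2-en-1-one | O=C1C(CO)=CC(C)(C)[C@H](C/C=C(/C)CC[C@H]2O[C@]2(C)CCO[Si](C)(C)C(C)(C)C)C1
F7 | step 15 | (5R)-5-({(2R,3S)-3-[(3E)-6-((tert-butyldimethylsilyl)oxy)-4-methylhex-3-en-1-yl]-3-methyloxiran-2-yl}methyl)-2-(hydroxymethyl)-4,4-dimethylcyclohex-2-en-1-one | O=C1C(CO)=CC(C)(C)[C@H](C[C@H]2O[C@@]2(C)CC/C=C(\C)CCO[Si](C)(C)C(C)(C)C)C1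
F8 | step 15 | (5R)-5-{[(2R,3S)-3-(2-{(2R,3R)-3-[2-((tert-butyldimethylsilyl)oxy)ethyl]-3-methyloxiran-2-yl}ethyl)-3-methyloxiran-2-yl]methyl}-2-(hydroxymethyl)-4,4-dimethylcyclohex-2-en-1-one | O=C1C(CO)=CC(C)(C)[C@H](C[C@H]2O[C@@]2(C)CC[C@H]3O[C@]3(C)CCO[Si](C)(C)C(C)(C)C)C1
F9 | step 15 | (5R)-5-{[(2R,3S)-3-(2-{(2R,3R)-3-(2-hydroxyethyl)-3-methyloxiran-2-yl}ethyl)-3-methyloxiran-2-yl]methyl}-2-(hydroxymethyl)-4,4-dimethylcyclohex-2-en-1-one | O=C1C(CO)=CC(C)(C)[C@H](C[C@H]2O[C@@]2(C)CC[C@H]3O[C@]3(C)CCO)C1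
F10 | step 15 | (5R)-2-(chloromethyl)-5-{[(2R,3S)-3-(2-{(2R,3R)-3-(2-hydroxyethyl)-3-methyloxiran-2-yl}ethyl)-3-methyloxiran-2-yl]methyl}-4,4-dimethylcyclohex-2-en-1-one | O=C1C(CCl)=CC(C)(C)[C@H](C[C@H]2O[C@@]2(C)CC[C@H]3O[C@]3(C)CCO)C1
F11 | step 15 | (5R)-2-(chloromethyl)-5-{[(2R,3S)-3-(2-{(2R,3R)-3-methyl-3-(2-oxoethyl)oxiran-2-yl}ethyl)-3-methyloxiran-2-yl]methyl}-4,4-dimethylcyclohex-2-en-1-one | O=C1C(CCl)=CC(C)(C)[C@H](C[C@H]2O[C@@]2(C)CC[C@H]3O[C@]3(C)CC=O)C1
F12 | step 15 | dichloro{[(4R)-4-{[(2R,3S)-3-(2-{(2R,3R)-3-methyl-3-(2-oxoethyl)oxiran-2-yl}ethyl)-3-methyloxiran-2-yl]methyl}-3,3-dimethyl-6-oxocyclohex-1-en-1-yl]methyl}chromium | O=C1C(C[Cr](Cl)Cl)=CC(C)(C)[C@H](C[C@H]2O[C@@]2(C)CC[C@H]3O[C@]3(C)CC=O)C1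
F13 | step 15 | (1R,3R,4S,7R,8R,10R,11S)-3,4:7,8-diepoxy-10-hydroxy-4,8,15,15-tetramethyl-12-methylidenebicyclo[9.3.1]pentadecan-13-one | C=C1C(=O)C[C@H]2C[C@H]3O[C@@]3(C)CC[C@H]3O[C@]3(C)C[C@@H](O)[C@H]1C2(C)C
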